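Mind the clock. The flasks noon, dawn, dusk and autumn are to run as below, and each will hold target, isomer of the product A and isomer of the product B. Report the share of target among these three, the selectivity.

| flask | starting material | reagent | remark | time |
|---|---|---|---|---|
| violet | 1.4 M | 1.47 M | run made earlier |  |
| grey | 0.70 M | 1.47 M | run made earlier |  |
| ochre | 2.8 M | 1.47 M | run made earlier |  |
| green | 1.4 M | 2.9 M | run made earlier |  |
| noon | 1.4 M | 1.47 M | one stirred flow tank at steady state, fed with the mixture as stated, mean residence time 3.0 h |  |
| dawn | 1.4 M (fed, over 1.50 h) | 1.47 M | all but starting material at the start; starting material goes in evenly over 1.50 h, the run ends at 3.0 h | 3.0 h |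
| dusk | 1.4 M | 1.47 M (fed, over 1.50 h) | a stirred flask in which reagent is dosed at a steady rate over 1.50 h without added volume, worked up at 3.0 h | 3.0 h |
| autumn | 1.4 M | 1.47 M | a closed flask charged with all of it at once and left for 3.0 h | 3.0 h |

- violet (time / min: target / %, isomer of the product A / %, isomer of the product B / %): 8.00: 28.8, 3.7, 1.2; 15.0: 36.4, 1.1, 2.1; 25.0: 37.8, 4.7, 7.2; 40.0: 34.9, 5.7, 11.6; 60.0: 32.8, 5.4, 14.8; 120: 28.6, 8.5, 20.4
- grey (time / h: target / %, isomer of the product A / %, isomer of the product B / %): 0.250: 41.0, 3.2, 2.8; 0.500: 44.4, 4.5, 9.6; 0.833: 41.9, 5.5, 12.9; 1.33: 36.7, 9.3, 22.2; 2.00: 34.0, 9.9, 25.4; 4.00: 29.2, 15.0, 29.6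
- ochre (time / h: target / %, isomer of the product A / %, isomer of the product B / %): 0.250: 27.5, 0.3, 1.6; 0.500: 27.7, 3.9, 5.7; 0.833: 26.4, 3.0, 9.4; 1.33: 22.3, 4.3, 12.4; 2.00: 19.9, 6.9, 15.2; 4.00: 17.4, 9.6, 16.7
- green (time / h: target / %, isomer of the product A / %, isomer of the product B / %): 0.250: 55.2, 3.4, 5.5; 0.500: 53.9, 5.3, 13.0; 1.00: 47.9, 9.3, 21.0; 2.00: 38.9, 12.6, 29.3; 4.00: 31.4, 18.2, 32.1

(readings scatter by 1 percentage point)

- the stated concentrations are those of everything mixed, before any reaction; amounts are the same in each set-up
- the numbers in the tables scatter with a standard deviation of 1 percentage point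
- the feed brings no volume worth counting
- the earlier runs were made in a closed, stirred flask

- the set-up with the highest share of target in all that became target or isomer of the product A or isomer of the product B, at the outlet or at the end ("none" if the first two lie within 2 percentage points) (noon / dawn / dusk / autumn / none)
- share of target in all that became target or isomer of the product A or isomer of the product B, at the outlet or at the end, noon
- share of target in all that became target or isomer of the product A or isomer of the product B, at the outlet or at the end, dawn
- share of target in all that became target or isomer of the product A or isomer of the product B, at the outlet or at the end, dusk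
- share of target in all that became target or isomer of the product A or isomer of the product B, at the outlet or at the end, autumn

First read the share from the earlier runs. At 4.00 h it is 39.6 % in grey, 39.8 % in ochre and 38.4 % in green, although [starting material] runs from 0.70 M to 2.8 M. So reckon by age, not by concentration.

Green reads 61.3 % at 1.00 h, 48.1 % at 2.00 h and 38.4 % at 4.00 h. Integrate a first-order decay of the share through these readings: share = floor + amplitude × exp(−λ × age). This gives the ageing rate λ, a relaxation rate, of 0.703 h⁻¹, a floor of 35.3 % and an amplitude of 52.4 %, all as readings.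

My reckoning: autumn, taken at age 3.0 h, ends at 41.6 %. Dawn and dusk, taken at a mean age of 2.25 h, end at 46.1 %. Noon has exponential ages about its mean residence time τ, so the exponential averages to 1/(1 + λτ), which gives 52.2 %, higher than the others. Do not leave autumn past 3.0 h: in green the share fell from 48.1 % at 2.00 h to 38.4 % at 4.00 h.

The forecast says noon, with 52 %, 46 %, 47 % and 43.5 % for noon, dawn, dusk and autumn, since “what counts is the time since each molecule formed”. It puts autumn above my figure.

The flasks give 50.1 %, 46.3 %, 46.3 % and 42.4 %, so noon leads.

    starting material + reagent ⇌ target (K = 1.16 M⁻¹, k = 0.0446 M⁻¹ min⁻¹)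
    starting material + reagent ⇌ isomer of the product A (K = 3.90 M⁻¹, k = 0.00211 M⁻¹ min⁻¹)
    target ⇌ isomer of the product B (K = 0.963, k = 0.0100 min⁻¹)

With the step from target to isomer of the product B struck out both ways, noon gives 74.5 %. Autumn's share reaches 47.4 % at 2.08 h, where λ gives 47.4 %. For grey at 4.00 h, λ gives 38.4 %, and without the scatter grey stands at 39.5 %.

The numbers in the tables come from a simulation for an exercise, and the scatter is random.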